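| setting | larch | elm | west | north-east |
|---|---|---|---|---|
| starting material | 1.5 M | 1.5 M | 1.5 M | 1.5 M |
| free catalyst | 0.75 mM | 3 mM | 1.5 mM | 1.5 mM |
| temperature | −15 °C | −4 °C |  |  |
| remark | run made earlier | run made earlier | at −20 °C throughout | at −20 °C until 12 d, from then on at 0 °C |
| time |  |  | 6.0 d | 25 d |

- larch (time / d: target / %, starting material / %): 2.50: 46.1, 47.0; 6.00: 54.5, 18.9; 12.0: 39.1, 3.3; 30.0: 5.8, 0
- elm (time / d: target / %, starting material / %): 4.00: 12.6, 0; 6.00: 3.6, 0.3; 12.0: 0.1, 0.3; 15.0: 0, 0

(readings scatter by 1 percentage point)

- which one finishes higher in amount of target, in percent of the starting material charged ("neither" within 2 percentage points) (west / north-east / neither)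
- amount of target at the end, in percent of the starting material charged, west
- amount of target at the end, in percent of the starting material charged, north-east

- the earlier runs were read with a standard deviation of 1 percentage point

- The constants these runs offer are first-order rate constants k, and I start with the loss of target: its late readings give k = 0.106 d⁻¹ in larch and 0.626 d⁻¹ in elm.
- I let temperature carry that change, which is my assumption, since the catalyst changed as well. Stretching ln k in a straight line to −20 °C gives 0.0473 d⁻¹, slower than larch by a factor 2.24. So the quantity I carry is the half-life of target at −20 °C, 14.7 d.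
- In larch, starting material falls at 0.302 d⁻¹ up to 2.50 d and at 0.280 d⁻¹ after it, so I read its rate as following its own amount (pseudo-first-order), with constant k_A.
- West has twice the catalyst of larch but stands colder, and these runs cannot separate the two effects, so I keep k_A unchanged.
- Two consecutive first-order steps then give my west 68.1% at 6.0 d.
- At 0 °C the same line gives a half-life of 0.580 d, and north-east spends 13.0 d there, about 22.4 half-lives, so I put west ahead.
- The forecast says west, with west at 46% (40% to 55%) and north-east at 0.2% (0% to 1.5%). Its ground is “Assuming first order in catalyst”, which puts target loss at 0.19 per day against my 0.0473 d⁻¹, and my west stands higher than its west.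
- West ends at 65.6% and north-east at 0%, so west finishes higher, and the forecast's west is 20 points low. Between 3.00 d and 6.00 d, over-reaction product in west rises by 8.7 points. The half-life 14.7 d, applied to the mean target of that stretch, gives 8.4 points.

    starting material + free catalyst → catalyst intermediate A (k = 29.3 L mol⁻¹ h⁻¹, Ea = 52.0 kJ mol⁻¹)
    catalyst intermediate A → catalyst intermediate B (k = 48.0 h⁻¹, Ea = 74.0 kJ mol⁻¹)
    catalyst intermediate B → free catalyst + target (k = 66.5 h⁻¹, Ea = 72.0 kJ mol⁻¹)
    target → over-reaction product (k = 0.00199 h⁻¹, Ea = 87.0 kJ mol⁻¹)
    2 catalyst intermediate B → spent catalyst (k = 171 L mol⁻¹ h⁻¹, Ea = 49.0 kJ mol⁻¹)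
    (constants at −20 °C)

- The neighbour is north-east read at 10 d, before its change at 12 d, so it is still at −20 °C. The half-life 14.7 d with k_A gives 67.7%, and the flask holds 66.0%.

(The runs are calculated for an exercise, and the scatter is random.)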